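**Retrosynthetic overview**
- Target ⇐ allylic oxidation of a triol ⇐ hydride opening of a bridged seven-membered lactone, with Pd/hydride removal of a C13 sulfone in the same operation.
- Key step: one cation–olefin cascade on an acyclic 3,4-seco polyene closes the only carbocycle through the C6–C11 bond, the bond that closes this ring in the presumed iridal biosynthesis. The C11 olefin carbon attacks a C6 allyl cation, and the C10 cation is trapped by the C3 carboxyl, so C6, C10 and C11 are set together.
- Seco-polyene ⇐ C1–C12 allylic bromide + C13–C23 allyl sulfone made from geranyl bromide (sulfone alkylation forms C12–C13).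
- C1–C12 part ⇐ (E)-dibromide of 2,3-dimethylbutadiene + propyne + formaldehyde; copper-catalysed anti-methylmagnesiation with aldehyde capture fixes the (Z)-C2=C7 olefin, and a 2,5-dihydrofuran stores that geometry.
- Ring order: dihydrofuran (temporary, opened in the key step) → cyclohexane → bridging lactone (same operation, opened one step later).

Assumption: locants are iridal locants (C1 = CHO, C2 = its α-carbon, C3–C5 = hydroxypropyl chain with OH on C3, C6–C11 = ring with C7 sp2, C10 carbinol, C11 quaternary, C12–C23 = side chain); the target is taken exactly as drawn, (6S,10R,11S), with C5, C12 and the C10 oxygen on one face of the ring.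
Assumption: which enantiomer of the squaramide in step 11 gives the drawn series cannot be predicted and is fixed by a one-off screen; both enantiomers are accessible.

**Step 1**
Reactants: 1 2,3-dimethylbuta-1,3-diene
Product: 2 (2E)-1,4-dibromo-2,3-dimethylbut-2-ene
Conditions: Br2, CH2Cl2, −20 °C; crystallise
Reagents that add atoms: bromine BrBr
Why: 1,4-addition of bromine to the conjugated diene gives the crystalline (E)-dibromide, which fixes the E geometry of the future C10=C11 olefin.

**Step 2**
Reactants: 2 (2E)-1,4-dibromo-2,3-dimethylbut-2-ene; 3 propyne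
Product: 6 (6E)-8-bromo-6,7-dimethyloct-6-en-2-yn-1-ol, via 1,3-dilithiopropyne 4 (not isolated), via lithium acetylide 5 (not isolated)
Conditions: 3, n-BuLi (2 equiv), TMEDA, Et2O/hexane, −78 to 0 °C; added to 2 (3 equiv, excess recovered), THF, −78 °C; CH2O (g), −78 °C; aq NH4Cl
Reagents that add atoms: formaldehyde C=O
Why: The sp3 carbanion of the propyne dianion displaces one allylic bromide (SN2 propargylation), the remaining lithium acetylide is inert to allylic bromide without copper or a dipolar additive, and it is then hydroxymethylated by formaldehyde.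

**Step 3**
Reactants: 6 (6E)-8-bromo-6,7-dimethyloct-6-en-2-yn-1-ol
Product: 8 (6E)-6,7-dimethyloct-6-en-2-yne-1,8-diol, via allylic acetate 7 (not isolated)
Conditions: KOAc, DMF, rt; then K2CO3, MeOH, rt
Reagents that add atoms: potassium acetate CC(=O)[O-].[K+]
Why: SN2 displacement of the primary allylic bromide by acetate followed by transesterification gives the alcohol without allylic transposition.

**Step 4**
Reactants: 8 (6E)-6,7-dimethyloct-6-en-2-yne-1,8-diol; 9 tert-butyl 4-oxobutanoate
Product: 11 tert-butyl (5Z)-4,7-dihydroxy-5-[(3E)-5-hydroxy-3,4-dimethylpent-3-en-1-yl]-6-methylhept-5-enoate (racemic), via vinylmagnesium chelate 10 (not isolated)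
Conditions: MeMgBr (5 equiv), CuI (15 mol %), THF, 0 °C to reflux; then 9 (4 equiv), −78 to −20 °C; aq NH4Cl at −20 °C
Reagents that add atoms: methylmagnesium bromide C[Mg]Br
Why: Copper-catalysed anti-carbomagnesiation of the 2-alkyn-1-ol puts methyl on C2 and an alkoxide-chelated magnesium on C7, and this vinyl Grignard adds to aldehyde 9, so the tetrasubstituted C2=C7 olefin forms with C1 and C6 cis (the new C6 carbinol centre is racemic and is erased in step 11).

**Step 5**
Reactants: 11 tert-butyl (5Z)-4,7-dihydroxy-5-[(3E)-5-hydroxy-3,4-dimethylpent-3-en-1-yl]-6-methylhept-5-enoate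
Product: 13 tert-butyl 3-{3-[(3E)-5-bromo-3,4-dimethylpent-3-en-1-yl]-4-methyl-2,5-dihydrofuran-2-yl}propanoate (racemic), via dihydrofuran mesylate 12 (not isolated)
Conditions: MsCl (2.2 equiv), Et3N, THF, −40 to 0 °C; then LiBr, 0 °C
Reagents that add atoms: lithium bromide [Li+].[Br-]
Why: Both primary allylic alcohols are mesylated in preference to the hindered secondary one, the C6 hydroxyl displaces the cis-disposed C1 mesylate (5-exo-tet Williamson closure to the 2,5-dihydrofuran, which locks the Z geometry and masks the C1 oxygen), and bromide displaces the remote C12 mesylate.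

**Step 6**
Reactants: 14 geranyl bromide
Product: 15 geranyl phenyl sulfone
Conditions: PhSO2Na, DMF, rt
Reagents that add atoms: sodium benzenesulfinate [Na+].[O-]S(=O)c1ccccc1
Why: S-alkylation of the sulfinate by the primary allylic bromide (SN2) gives the sulfone with the (E)-olefin intact.

**Step 7**
Reactants: 15 geranyl phenyl sulfone
Product: 16 (2E,6E)-2,6-dimethyl-8-(phenylsulfonyl)octa-2,6-dien-1-ol
Conditions: SeO2 (0.1 equiv), t-BuOOH (2 equiv), CH2Cl2, 0 °C to rt
Reagents that add atoms: tert-butyl hydroperoxide CC(C)(C)OO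
Why: SeO2-catalysed allylic oxidation (ene reaction then [2,3] shift) hydroxylates the (E)-methyl of the electron-rich terminal olefin and leaves the sulfone-deactivated olefin alone.

**Step 8**
Reactants: 16 (2E,6E)-2,6-dimethyl-8-(phenylsulfonyl)octa-2,6-dien-1-ol
Product: 17 [(2E,6E)-8-bromo-3,7-dimethylocta-2,6-dien-1-yl]sulfonylbenzene
Conditions: CBr4, PPh3, CH2Cl2, 0 °C
Reagents that add atoms: carbon tetrabromide BrC(Br)(Br)Br
Why: Appel bromination converts the primary allylic alcohol into the bromide under neutral conditions without allylic shift.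

**Step 9**
Reactants: 17 [(2E,6E)-8-bromo-3,7-dimethylocta-2,6-dien-1-yl]sulfonylbenzene; 18 2,3-dimethylbut-1-ene
Product: 20 [(2E,6E)-3,7,11-trimethyl-10-methylidenedodeca-2,6-dien-1-yl]sulfonylbenzene, via 2-isopropylallyllithium 19 (not isolated)
Conditions: 18, n-BuLi, TMEDA, hexane, rt; THF, −78 °C; slow addition of 17 to 3 equiv of 19; aq NH4Cl
Reagents that add atoms: none
Why: Allylic lithiation of the methyl group gives an allyl anion with two equivalent CH2 termini that displaces the allylic bromide (SN2), which installs the CH2–C(=CH2)–CH(CH3)2 terminus in one step; inverse addition into excess 19 keeps the transiently deprotonated sulfone from alkylating another molecule.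

**Step 10**
Reactants: 13 tert-butyl 3-{3-[(3E)-5-bromo-3,4-dimethylpent-3-en-1-yl]-4-methyl-2,5-dihydrofuran-2-yl}propanoate; 20 [(2E,6E)-3,7,11-trimethyl-10-methylidenedodeca-2,6-dien-1-yl]sulfonylbenzene
Product: 22 tert-butyl 3-{4-methyl-3-[(3E,7E,11E)-3,4,8,12,16-pentamethyl-15-methylidene-6-(phenylsulfonyl)heptadeca-3,7,11-trien-1-yl]-2,5-dihydrofuran-2-yl}propanoate (stereoisomer mixture at the ring carbon and the sulfonyl carbon), via lithiated sulfone 21 (not isolated)
Conditions: 20, n-BuLi, THF, −78 °C; then 13, −78 to −40 °C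
Reagents that add atoms: none
Why: Alkylation of the lithiated allyl sulfone by the primary allylic bromide (Biellmann-type coupling) forms C12–C13 without touching olefin geometry, and the sulfone is kept to deactivate and shield the C14=C15 olefin in step 11; both stereocentres of 22 are erased later.

**Step 11**
Reactants: 22 tert-butyl 3-{4-methyl-3-[(3E,7E,11E)-3,4,8,12,16-pentamethyl-15-methylidene-6-(phenylsulfonyl)heptadeca-3,7,11-trien-1-yl]-2,5-dihydrofuran-2-yl}propanoate
Product: 24 (6S,10R,11S) bridged 3,10-lactone (2-oxabicyclo[4.3.1]decan-3-one core) with free C1 hydroxyl and C13 sulfone, via trimethylsilyl ether 23 (not isolated)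
Conditions: TMSOTf (1.3 equiv), chiral arylpyrrolidine squaramide (10 mol %), 2,6-di-tert-butyl-4-methylpyridine (1.5 equiv), toluene/CH2Cl2, −78 °C; aq citric acid, THF
Reagents that add atoms: none
Why: Proposed new method: the silyl triflate, bound through its triflate to the chiral squaramide, silylates the dihydrofuran oxygen and ionises C6–O to a C6–C7–C2 allyl cation whose C2 end keeps its geometry because the ring held C1 cis to C6; the C10=C11 olefin attacks C6 through a chair in which the C5 chain is pseudoaxial (A(1,3) strain with C1) and the C11 methyl is axial (it is cis to C9 in the E olefin), so C12 ends cis to C5; the C10 cation is captured on that same face by the axial C3 ester carbonyl with loss of isobutene, so the C10 oxygen is cis to both chains; the squaramide-bound triflate ion pair differentiates the two faces of the allyl cation, which sets the absolute configuration; this mirrors the biosynthetic closure of this ring, and the closest known reactions are Johnson allyl-cation-initiated cation–olefin cyclisation, carboxyl-terminated polyene cyclisation (homofarnesic acid to sclareolide) and squaramide/silyl triflate-catalysed enantioselective SN1 alkylation of carbocations by π-nucleophiles.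

**Step 12**
Reactants: 24 (6S,10R,11S) bridged 3,10-lactone with free C1 hydroxyl and C13 sulfone
Product: 25 (2Z)-2-[(2S,3S,4R)-4-hydroxy-2-(3-hydroxypropyl)-3,4-dimethyl-3-[(3E,7E)-4,8,12-trimethyl-11-methylidenetrideca-3,7-dien-1-yl]cyclohexylidene]propan-1-ol
Conditions: PdCl2(dppp) (5 mol %), LiBHEt3 (6 equiv), THF, 0 °C to rt
Reagents that add atoms: none
Why: Zerovalent palladium ionises the allylic sulfone and hydride is delivered to the less hindered C13 terminus with retention of the (E)-C14=C15 olefin (Pd-catalysed reductive desulfonylation), while the same hydride reduces the lactone to the C3 primary and C10 tertiary alcohols without touching a stereocentre.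

**Step 13**
Reactants: 25 (2Z)-2-[(2S,3S,4R)-4-hydroxy-2-(3-hydroxypropyl)-3,4-dimethyl-3-[(3E,7E)-4,8,12-trimethyl-11-methylidenetrideca-3,7-dien-1-yl]cyclohexylidene]propan-1-ol
Product: 26 (2Z)-2-[(2S,3S,4R)-4-hydroxy-2-(3-hydroxypropyl)-3,4-dimethyl-3-[(3E,7E)-4,8,12-trimethyl-11-methylidenetrideca-3,7-dien-1-yl]cyclohexylidene]propanal
Conditions: activated MnO2 (excess), CH2Cl2, rt
Reagents that add atoms: none
Why: Activated MnO2 oxidises only the allylic primary alcohol (chemoselective allylic oxidation), leaves the saturated primary and the tertiary alcohol untouched and does not isomerise the tetrasubstituted olefin.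

**Compound list**
1 | 2,3-dimethylbuta-1,3-diene | C=C(C)C(C)=C | starting material
2 | (2E)-1,4-dibromo-2,3-dimethylbut-2-ene | BrC/C(C)=C(\C)CBr | intermediate
3 | propyne | CC#C | starting material
4 | 1,3-dilithiopropyne | [Li]CC#C[Li] | intermediate
5 | [(5E)-7-bromo-5,6-dimethylhept-5-en-1-yn-1-yl]lithium | [Li]C#CCC/C(C)=C(\C)CBr | intermediate
6 | (6E)-8-bromo-6,7-dimethyloct-6-en-2-yn-1-ol | OCC#CCC/C(C)=C(\C)CBr | intermediate
7 | (2E)-8-hydroxy-2,3-dimethyloct-2-en-6-yn-1-yl acetate | CC(=O)OC/C(C)=C(\C)CCC#CCO | intermediate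
8 | (6E)-6,7-dimethyloct-6-en-2-yne-1,8-diol | OCC#CCC/C(C)=C(\C)CO | intermediate
9 | tert-butyl 4-oxobutanoate | CC(C)(C)OC(=O)CCC=O | starting material
10 | [(2Z,6E)-1,8-bis(bromomagnesiooxy)-2,6,7-trimethylocta-2,6-dien-3-yl]magnesium bromide | Br[Mg]OC/C(C)=C(\C)CC/C([Mg]Br)=C(\C)CO[Mg]Br | intermediate
11 | tert-butyl (5Z)-4,7-dihydroxy-5-[(3E)-5-hydroxy-3,4-dimethylpent-3-en-1-yl]-6-methylhept-5-enoate, racemic at C4 | CC(C)(C)OC(=O)CCC(O)/C(CC/C(C)=C(\C)CO)=C(/C)CO | intermediate
12 | tert-butyl 3-{3-[(3E)-3,4-dimethyl-5-(methylsulfonyloxy)pent-3-en-1-yl]-4-methyl-2,5-dihydrofuran-2-yl}propanoate, racemic | CC(C)(C)OC(=O)CCC1OCC(C)=C1CC/C(C)=C(\C)COS(C)(=O)=O | intermediate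
13 | tert-butyl 3-{3-[(3E)-5-bromo-3,4-dimethylpent-3-en-1-yl]-4-methyl-2,5-dihydrofuran-2-yl}propanoate, racemic | CC(C)(C)OC(=O)CCC1OCC(C)=C1CC/C(C)=C(\C)CBr | intermediate
14 | geranyl bromide, (2E)-1-bromo-3,7-dimethylocta-2,6-diene | CC(C)=CCC/C(C)=C/CBr | starting material
15 | geranyl phenyl sulfone, [(2E)-3,7-dimethylocta-2,6-dien-1-yl]sulfonylbenzene | CC(C)=CCC/C(C)=C/CS(=O)(=O)c1ccccc1 | intermediate
16 | (2E,6E)-2,6-dimethyl-8-(phenylsulfonyl)octa-2,6-dien-1-ol | OC/C(C)=C/CC/C(C)=C/CS(=O)(=O)c1ccccc1 | intermediate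
17 | [(2E,6E)-8-bromo-3,7-dimethylocta-2,6-dien-1-yl]sulfonylbenzene | BrC/C(C)=C/CC/C(C)=C/CS(=O)(=O)c1ccccc1 | intermediate
18 | 2,3-dimethylbut-1-ene | C=C(C)C(C)C | starting material
19 | (3-methyl-2-methylidenebutyl)lithium (2-isopropylallyllithium) | [Li]CC(=C)C(C)C | intermediate
20 | [(2E,6E)-3,7,11-trimethyl-10-methylidenedodeca-2,6-dien-1-yl]sulfonylbenzene | C=C(CC/C(C)=C/CC/C(C)=C/CS(=O)(=O)c1ccccc1)C(C)C | intermediate
21 | 20 lithiated at the sulfonyl-bearing carbon | C=C(CC/C(C)=C/CC/C(C)=C/C([Li])S(=O)(=O)c1ccccc1)C(C)C | intermediate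
22 | tert-butyl 3-{4-methyl-3-[(3E,7E,11E)-3,4,8,12,16-pentamethyl-15-methylidene-6-(phenylsulfonyl)heptadeca-3,7,11-trien-1-yl]-2,5-dihydrofuran-2-yl}propanoate, stereoisomer mixture at the dihydrofuran C2 and the sulfonyl carbon | C=C(CC/C(C)=C/CC/C(C)=C/C(S(=O)(=O)c1ccccc1)C/C(C)=C(\C)CCC1=C(C)COC1CCC(=O)OC(C)(C)C)C(C)C | intermediate
23 | C1 trimethylsilyl ether of 24 | C=C(CC/C(C)=C/CC/C(C)=C/C(S(=O)(=O)c1ccccc1)C[C@@]2(C)[C@@H](CCC3=O)/C(=C(/C)CO[Si](C)(C)C)CC[C@@]2(C)O3)C(C)C | intermediate
24 | (6S,10R,11S) bridged lactone, iridal locants: C3 carboxyl esterified by the C10 oxygen (2-oxabicyclo[4.3.1]decan-3-one core); C7=C2(CH3)CH2OH with CH2OH cis to C6; CH3 on C10 and on C11; C11 chain CH2–CH(SO2Ph)–CH=C(CH3)–CH2CH2–CH=C(CH3)–CH2CH2–C(=CH2)–CH(CH3)2 with E olefins; both C13 epimers | C=C(CC/C(C)=C/CC/C(C)=C/C(S(=O)(=O)c1ccccc1)C[C@@]2(C)[C@@H](CCC3=O)/C(=C(/C)CO)CC[C@@]2(C)O3)C(C)C | intermediate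
25 | (2Z)-2-[(2S,3S,4R)-4-hydroxy-2-(3-hydroxypropyl)-3,4-dimethyl-3-[(3E,7E)-4,8,12-trimethyl-11-methylidenetrideca-3,7-dien-1-yl]cyclohexylidene]propan-1-ol | C=C(CC/C(C)=C/CC/C(C)=C/CC[C@@]1(C)[C@@H](CCCO)/C(=C(/C)CO)CC[C@@]1(C)O)C(C)C | intermediate
26 | (2Z)-2-[(2S,3S,4R)-4-hydroxy-2-(3-hydroxypropyl)-3,4-dimethyl-3-[(3E,7E)-4,8,12-trimethyl-11-methylidenetrideca-3,7-dien-1-yl]cyclohexylidene]propanal | C=C(CC/C(C)=C/CC/C(C)=C/CC[C@@]1(C)[C@@H](CCCO)/C(=C(/C)C=O)CC[C@@]1(C)O)C(C)C | target

**Step count**
Total step count: 13. Longest linear sequence: 9 steps (steps 1–5 and 10–13); the side-chain sulfone (steps 6–9) joins at step 10.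

**Three steps most likely to fail**

Step 11 is the least certain. The seven-membered lactone trap has to outrun elimination, closure onto C10 instead of C11, and capture of the C10 cation by the C14=C15 olefin. Enantiocontrol by the squaramide-bound triflate is unproven for this allyl cation. Fallback: give up catalyst control and resolve. Setting out from 22, TMSOTf and 2,6-di-tert-butyl-4-methylpyridine alone (CH2Cl2, −78 °C, same work-up) give the racemic bridged lactone F1. The conditions of step 12 convert it into the racemic triol F2. Its enantiomers are separated on an amylose tris(3,5-dimethylphenylcarbamate) stationary phase, and the (2S,3S,4R) enantiomer is 25, where the route is rejoined.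

Step 4 may fail because methylmagnesiation of an internal alkynol is slow and the aldehyde must compete for the chelated vinyl Grignard against residual MeMgBr. Fallback: separate the two events and form C6–C7 by chromium chemistry. Setting out from 8, the same CuI-catalysed methylmagnesiation is quenched with iodine to give the vinyl iodide F3. Nozaki–Hiyama–Kishi coupling of F3 with 9 (CrCl2, NiCl2 cat., DMF/THF, rt) gives 11, where the route is rejoined.

Step 9 may fail because the allyl anion first deprotonates the sulfone, and the resulting carbanion can alkylate a second molecule. Fallback: build the terminus through a soft enolate. Setting out from 17, alkylation of methyl 4-methyl-3-oxopentanoate (K2CO3, acetone) gives the keto ester F4. Krapcho dealkoxycarbonylation (LiCl, wet DMSO, 140 °C) gives the isopropyl ketone F5. Wittig methylenation (Ph3P=CH2 in excess, THF) gives 20, where the route is rejoined.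

**Further compounds**
F1 | step 11 | racemic bridged lactone, constitution and relative configuration of 24, both C13 epimers | C=C(CC/C(C)=C/CC/C(C)=C/C(S(=O)(=O)c1ccccc1)CC2(C)C(CCC3=O)/C(=C(/C)CO)CCC2(C)O3)C(C)C
F2 | step 11 | racemic triol, constitution and relative configuration of 25 | C=C(CC/C(C)=C/CC/C(C)=C/CCC1(C)C(CCCO)/C(=C(/C)CO)CCC1(C)O)C(C)C
F3 | step 4 | (2Z,6E)-3-iodo-2,6,7-trimethylocta-2,6-diene-1,8-diol | OC/C(C)=C(\I)CC/C(C)=C(\C)CO
F4 | step 9 | methyl (4E,8E)-4,8-dimethyl-2-(2-methylpropanoyl)-10-(phenylsulfonyl)deca-4,8-dienoate | COC(=O)C(C/C(C)=C/CC/C(C)=C/CS(=O)(=O)c1ccccc1)C(=O)C(C)C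
F5 | step 9 | (6E,10E)-2,6,10-trimethyl-12-(phenylsulfonyl)dodeca-6,10-dien-3-one | CC(C)C(=O)CC/C(C)=C/CC/C(C)=C/CS(=O)(=O)c1ccccc1
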